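**Retrosynthetic overview**
1. Target ⇐ the corresponding formyl compound (CHO → CH3 through its tosylhydrazone) ⇐ a ring B ketone by one-carbon homologation; the methyl-bearing CH centre is set by equilibration.
2. Ring B ketone ⇐ key step: arylative semipinacol ring expansion of a cis-hydrindanyl isopropenyl carbinol with an ortho-iodophenol ester. The cyclopentanol becomes the cyclohexanone, and the benzylic quaternary centre and the CH2–aryl bond form in the same step.
3. Carbinol ⇐ cis-hydrindanone + isopropenylmagnesium bromide; hydrindanone ⇐ methylenecyclohexane annulation on 3-methylcyclopent-2-en-1-one (asymmetric conjugate addition of an alkenylalane made from 5-chloropent-1-yne, then enolate alkylation).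
4. Aryl iodide ⇐ 4-iodophenol by methoxycarbonylation and ortho-iodination.
5. Ring order: cyclopentenone (bought) → ring A (annulation, carries the exocyclic methylene from the start) → ring B (expansion of the five-membered ring).

Assumption: the SMILES is read as absolute, (1R,2S,4aS,8aR) in decalin numbering, i.e. a cis-fused decalin with the ring-fusion hydrogen and all three methyl groups on one face. The facial sense of the chiral copper catalyst in step 3 is not verified here; the ligand enantiomer that gives the (S) ketone is to be chosen.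

**Step 1**
Reactants: 1 4-iodophenol
Product: 2 methyl 4-hydroxybenzoate
Conditions: Pd(OAc)2 (2 mol %), PPh3 (4 mol %), CO (1 atm), NaOAc (1.5 equiv), MeOH, 60 °C
Reagents that add atoms: carbon monoxide, [C-]#[O+]; methanol, CO
Why: Palladium-catalysed alkoxycarbonylation of an aryl iodide (oxidative addition, CO insertion, methanolysis of the acylpalladium); the free phenol is tolerated and no stereocentre is involved.

**Step 2**
Reactants: 2 methyl 4-hydroxybenzoate
Product: 3 methyl 4-hydroxy-3-iodobenzoate
Conditions: N-iodosuccinimide (1.0 equiv), CF3CO2H (10 mol %), MeCN, 0 → 25 °C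
Reagents that add atoms: N-iodosuccinimide, O=C1CCC(=O)N1I
Why: Electrophilic aromatic iodination; the hydroxyl (ortho/para) and the ester (meta) both direct to C3 because para is blocked, and one equivalent of reagent limits di-iodination.

**Step 3**
Reactants: 4 5-chloropent-1-yne; 5 3-methylcyclopent-2-en-1-one
Product: 8 (3S)-3-(5-chloropent-1-en-2-yl)-3-methylcyclopentan-1-one, via alkenylalane 6 (not isolated), via aluminium enolate 7 (not isolated)
Conditions: 4 (2.0 equiv), i-Bu2AlH (1.9 equiv), NiCl2(dppp) (3 mol %), THF, 22 °C; then 5 (1.0 equiv), CuCl2·2H2O (5 mol %), chiral sulfonate-bearing imidazolinium salt (NHC precursor, 5.5 mol %), THF, −30 °C; then 1 M HCl, 0 °C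
Reagents that add atoms: diisobutylaluminium hydride, CC(C)C[AlH]CC(C)C (its aluminium group is held in 6 and 7 only)
Why: Nickel-catalysed α-selective hydroalumination puts aluminium on the internal alkyne carbon, and NHC–copper-catalysed asymmetric conjugate addition transfers this alkenyl group (in preference to isobutyl) to the β-carbon of 5, the chiral ligand shielding one enone face so that the quaternary centre is formed as (S).

**Step 4**
Reactants: 8 (3S)-3-(5-chloropent-1-en-2-yl)-3-methylcyclopentan-1-one
Product: 9 (3aS,7aS)-3a-methyl-4-methylideneoctahydro-1H-inden-1-one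
Conditions: KOt-Bu (1.2 equiv), t-BuOH/THF, 25 °C
Reagents that add atoms: none
Why: Intramolecular enolate alkylation (6-exo-tet, methylenecyclohexane annulation): only the enolate on the CH2 between the carbonyl and the quaternary carbon can reach the chloride, and the tether can close only on its own face, so the ring fusion is cis (7a-H syn to 3a-CH3), which is also the preferred arrangement at this epimerisable centre.

**Step 5**
Reactants: 9 (3aS,7aS)-3a-methyl-4-methylideneoctahydro-1H-inden-1-one; 10 isopropenylmagnesium bromide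
Product: 12 (1R,3aS,7aS)-3a-methyl-4-methylidene-1-(prop-1-en-2-yl)octahydro-1H-inden-1-ol, via bromomagnesium alkoxide 11 (not isolated)
Conditions: 10 (1.5 equiv), LaCl3·2LiCl (0.3 equiv), THF, −40 → 0 °C; then H2O
Reagents that add atoms: none
Why: Lanthanum-assisted Grignard 1,2-addition (enolisation suppressed); the nucleophile is expected to attack from the convex face of the cis-hydrindanone, anti to the C7 methylene on the adjacent ring-fusion carbon, placing the isopropenyl group syn to 7a-H and 3a-CH3 (1R).

**Step 6**
Reactants: 12 (1R,3aS,7aS)-3a-methyl-4-methylidene-1-(prop-1-en-2-yl)octahydro-1H-inden-1-ol; 3 methyl 4-hydroxy-3-iodobenzoate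
Product: 13 methyl 4-hydroxy-3-{[(1S,4aS,8aS)-1,4a-dimethyl-5-methylidene-2-oxodecahydronaphthalen-1-yl]methyl}benzoate
Conditions: 3 (1.2 equiv), Pd(OAc)2 (10 mol %), P(2-furyl)3 (20 mol %), AgOAc (1.3 equiv), ClCH2CH2Cl, 60 °C
Reagents that add atoms: none
Why: Proposed new method: zerovalent palladium inserts into the C–I bond of 3, AgOAc removes iodide, and the electrophilic arylpalladium acetate binds the isopropenyl alkene of 12 next to the hydroxyl; the C1–C7a bond then migrates anti to palladium onto the internal alkene carbon while acetate takes the hydroxyl proton (Wacker-type semipinacol ring expansion, cyclopentanol to cyclohexanone; the tertiary C7a migrates rather than the C2 methylene), leaving a neopentyl alkyl(aryl)palladium with no β-hydrogen that can only reductively eliminate to form the CH2–aryl bond; C7a migrates with retention, so the cis ring fusion is carried over, and the new quaternary centre (1S) is set by the rotamer that keeps the small methyl over the ring and the palladium-bearing CH2 outside, next to the C–O bond; the hindered 4-methylidene alkene has no hydroxyl to direct palladium and no internal nucleophile and is expected to remain a spectator; the closest known reaction types are the divalent-palladium-catalysed semipinacol ring expansion of strained 1-alkenylcyclobutanols and the copper-catalysed arylative semipinacol rearrangement of tertiary allylic alcohols with diaryliodonium salts, neither shown for an unstrained cyclopentanol, an aryl iodide partner with a free phenol, or a substrate with a second alkene.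

**Step 7**
Reactants: 13 methyl 4-hydroxy-3-{[(1S,4aS,8aS)-1,4a-dimethyl-5-methylidene-2-oxodecahydronaphthalen-1-yl]methyl}benzoate
Product: 15 methyl 3-{[(1S,2S,4aS,8aR)-2-formyl-1,4a-dimethyl-5-methylidenedecahydronaphthalen-1-yl]methyl}-4-hydroxybenzoate, via enol ether 14 (not isolated)
Conditions: Ph3P(CH2OMe)Cl (4 equiv), KN(SiMe3)2 (4.5 equiv), THF, 0 → 40 °C; then 1 M HCl/THF, 25 °C; then K2CO3, MeOH, 25 °C
Reagents that add atoms: (methoxymethyl)triphenylphosphonium chloride, COC[P+](c1ccccc1)(c1ccccc1)c1ccccc1.[Cl-]; water, O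
Why: Wittig methoxymethylenation and enol-ether hydrolysis (one-carbon homologation), then base equilibration of the enolisable formyl centre: the axial position at C2 is 1,3-diaxial to the C8 ring methylene of the cis-decalin, so the equatorial formyl epimer (2S, syn to the C1 methyl) should be favoured by roughly 2 kcal/mol (a conformational estimate), and the phenoxide present under base deactivates the para ester.

**Step 8**
Reactants: 15 methyl 3-{[(1S,2S,4aS,8aR)-2-formyl-1,4a-dimethyl-5-methylidenedecahydronaphthalen-1-yl]methyl}-4-hydroxybenzoate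
Product: 17 methyl 4-hydroxy-3-{[(1R,2S,4aS,8aR)-1,2,4a-trimethyl-5-methylidenedecahydronaphthalen-1-yl]methyl}benzoate, via tosylhydrazone 16 (not isolated)
Conditions: TsNHNH2 (1.1 equiv), MeOH, 25 °C; then catecholborane (3 equiv), CHCl3, 0 °C; then NaOAc·3H2O, 60 °C
Reagents that add atoms: 4-methylbenzenesulfonohydrazide, Cc1ccc(cc1)S(=O)(=O)NN (its atoms are held in 16 only)
Why: Tosylhydrazone formation and hydride reduction (Caglioti-type reduction): hydride adds to C=N, sulfinate is lost and the diazene expels N2, turning CHO into CH3 without touching the adjacent stereocentre, the ester or the 1,1-disubstituted alkene.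

**Compound list**
1 | 4-iodophenol | Oc1ccc(I)cc1 | starting material
2 | methyl 4-hydroxybenzoate | COC(=O)c1ccc(O)cc1 | intermediate
3 | methyl 4-hydroxy-3-iodobenzoate | COC(=O)c1ccc(O)c(I)c1 | intermediate
4 | 5-chloropent-1-yne | C#CCCCCl | starting material
5 | 3-methylcyclopent-2-en-1-one | CC1=CC(=O)CC1 | starting material
6 | (5-chloropent-1-en-2-yl)bis(2-methylpropyl)alumane | C=C(CCCCl)[Al](CC(C)C)CC(C)C | intermediate (not isolated)
7 | {[(3S)-3-(5-chloropent-1-en-2-yl)-3-methylcyclopent-1-en-1-yl]oxy}bis(2-methylpropyl)alumane | C=C(CCCCl)[C@]1(C)C=C(O[Al](CC(C)C)CC(C)C)CC1 | intermediate (not isolated)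
8 | (3S)-3-(5-chloropent-1-en-2-yl)-3-methylcyclopentan-1-one | C=C(CCCCl)[C@]1(C)CC(=O)CC1 | intermediate
9 | (3aS,7aS)-3a-methyl-4-methylideneoctahydro-1H-inden-1-one | C=C1CCC[C@@H]2C(=O)CC[C@]12C | intermediate
10 | isopropenylmagnesium bromide | C=C(C)[Mg]Br | starting material
11 | bromomagnesium (1R,3aS,7aS)-3a-methyl-4-methylidene-1-(prop-1-en-2-yl)octahydro-1H-inden-1-olate | C=C1CCC[C@@H]2[C@@](O[Mg]Br)(C(C)=C)CC[C@]12C | intermediate (not isolated)
12 | (1R,3aS,7aS)-3a-methyl-4-methylidene-1-(prop-1-en-2-yl)octahydro-1H-inden-1-ol | C=C1CCC[C@@H]2[C@@](O)(C(C)=C)CC[C@]12C | intermediate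
13 | methyl 4-hydroxy-3-{[(1S,4aS,8aS)-1,4a-dimethyl-5-methylidene-2-oxodecahydronaphthalen-1-yl]methyl}benzoate | C=C1CCC[C@@H]2[C@](C)(Cc3cc(C(=O)OC)ccc3O)C(=O)CC[C@]12C | intermediate
14 | methyl 4-hydroxy-3-{[(1S,4aS,8aS)-2-(methoxymethylidene)-1,4a-dimethyl-5-methylidenedecahydronaphthalen-1-yl]methyl}benzoate (E/Z mixture) | C=C1CCC[C@@H]2[C@](C)(Cc3cc(C(=O)OC)ccc3O)C(=COC)CC[C@]12C | intermediate (not isolated)
15 | methyl 3-{[(1S,2S,4aS,8aR)-2-formyl-1,4a-dimethyl-5-methylidenedecahydronaphthalen-1-yl]methyl}-4-hydroxybenzoate | C=C1CCC[C@@H]2[C@](C)(Cc3cc(C(=O)OC)ccc3O)[C@@H](C=O)CC[C@]12C | intermediate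
16 | methyl 4-hydroxy-3-{[(1S,2S,4aS,8aR)-1,4a-dimethyl-5-methylidene-2-{[2-(4-methylbenzenesulfonyl)hydrazinylidene]methyl}decahydronaphthalen-1-yl]methyl}benzoate | C=C1CCC[C@@H]2[C@](C)(Cc3cc(C(=O)OC)ccc3O)[C@@H](C=NNS(=O)(=O)c3ccc(C)cc3)CC[C@]12C | intermediate (not isolated)
17 | methyl 4-hydroxy-3-{[(1R,2S,4aS,8aR)-1,2,4a-trimethyl-5-methylidenedecahydronaphthalen-1-yl]methyl}benzoate | C=C1CCC[C@@H]2[C@](C)(Cc3cc(C(=O)OC)ccc3O)[C@@H](C)CC[C@]12C | target

**Step count and risks**
Total steps: 8. Longest linear sequence: 6 (steps 3 to 8); the aryl branch (steps 1 and 2) joins at step 6.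

Most likely to fail:

Step 6 (the proposed new ring expansion). Risks are slow migration of the unstrained ring, Heck-type arylation at either alkene, and capture by the phenol oxygen. The known-chemistry fallback sets out from 12 and comes back at 13. Hydroxyl-directed epoxidation of 12 (VO(acac)2, t-BuOOH, CH2Cl2, 0 °C; the isolated methylidene is not epoxidised) gives the epoxy alcohol (1R,3aS,7aS)-3a-methyl-4-methylidene-1-[(2S)-2-methyloxiran-2-yl]octahydro-1H-inden-1-ol F1; this diastereomer is expected because the ring CH2, not the ring-fusion CH, eclipses the alkene methyl in the directed transition state. BF3·OEt2 in CH2Cl2 at −78 °C opens the epoxide at its tertiary carbon and the ring-fusion carbon migrates anti to the leaving oxygen (epoxy-alcohol semipinacol ring expansion) to give the hydroxy ketone (1R,4aS,8aS)-1-(hydroxymethyl)-1,4a-dimethyl-5-methylideneoctahydronaphthalen-2(1H)-one F2. I2, PPh3 and imidazole in toluene at 70 °C give the iodide (1S,4aS,8aS)-1-(iodomethyl)-1,4a-dimethyl-5-methylideneoctahydronaphthalen-2(1H)-one F3, which has no α-hydrogen and cannot eliminate. Nickel-catalysed reductive cross-electrophile coupling of F3 with 3 (NiI2, 4,4'-di-tert-butyl-2,2'-bipyridine, Zn, DMPU, 60 °C) then gives 13.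

Step 3 (asymmetric conjugate addition of a branched alkenylalane to a cyclopentenone; reactivity and ee are uncertain). The fallback sets out from 4 and comes back at 8; it changes how the nucleophile is made and the catalyst family. Markovnikov hydrobromination of 4 (HBr, Et4NBr, CH2Cl2) gives 2-bromo-5-chloropent-1-ene F4. Bromine–lithium exchange (t-BuLi, 2 equiv, Et2O, −78 °C) gives (5-chloropent-1-en-2-yl)lithium F5, and Me2AlCl converts it into (5-chloropent-1-en-2-yl)dimethylalumane F6. Copper-catalysed asymmetric conjugate addition of F6 to 5 with copper thiophene-2-carboxylate Cu(O2CC4H3S) (10 mol %) and a chiral phosphinamine ligand in Et2O at −10 °C gives the enolate {[(3S)-3-(5-chloropent-1-en-2-yl)-3-methylcyclopent-1-en-1-yl]oxy}dimethylalumane F7, which 1 M HCl hydrolyses to 8.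

Step 7 (Wittig reaction on a ketone flanked by a quaternary carbon). The fallback sets out from 13 and comes back at 15. Dimethylsulfonium methylide (Me3SI, KN(SiMe3)2, THF/DMSO, 0 °C), a small ylide that still adds to hindered ketones, gives the spiro-epoxide methyl 4-hydroxy-3-{[(1'S,4a'S,8a'S)-1',4a'-dimethyl-5'-methylideneoctahydro-1'H-spiro[oxirane-2,2'-naphthalen]-1'-yl]methyl}benzoate F8 (either configuration at the spiro carbon). BF3·OEt2 at −78 °C (Meinwald rearrangement with 1,2-hydride shift) gives the aldehyde as an epimer mixture, which K2CO3 in MeOH equilibrates to 15.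

**Further compounds**
F1 | step 6 | (1R,3aS,7aS)-3a-methyl-4-methylidene-1-[(2S)-2-methyloxiran-2-yl]octahydro-1H-inden-1-ol | C=C1CCC[C@@H]2[C@@](O)([C@]3(C)CO3)CC[C@]12C
F2 | step 6 | (1R,4aS,8aS)-1-(hydroxymethyl)-1,4a-dimethyl-5-methylideneoctahydronaphthalen-2(1H)-one | C=C1CCC[C@@H]2[C@](C)(CO)C(=O)CC[C@]12C
F3 | step 6 | (1S,4aS,8aS)-1-(iodomethyl)-1,4a-dimethyl-5-methylideneoctahydronaphthalen-2(1H)-one | C=C1CCC[C@@H]2[C@](C)(CI)C(=O)CC[C@]12C
F4 | step 3 | 2-bromo-5-chloropent-1-ene | C=C(Br)CCCCl
F5 | step 3 | (5-chloropent-1-en-2-yl)lithium | [Li]C(=C)CCCCl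
F6 | step 3 | (5-chloropent-1-en-2-yl)dimethylalumane | C=C(CCCCl)[Al](C)C
F7 | step 3 | {[(3S)-3-(5-chloropent-1-en-2-yl)-3-methylcyclopent-1-en-1-yl]oxy}dimethylalumane | C=C(CCCCl)[C@]1(C)C=C(O[Al](C)C)CC1
F8 | step 7 | methyl 4-hydroxy-3-{[(1'S,4a'S,8a'S)-1',4a'-dimethyl-5'-methylideneoctahydro-1'H-spiro[oxirane-2,2'-naphthalen]-1'-yl]methyl}benzoate | C=C1CCC[C@@H]2[C@](C)(Cc3cc(C(=O)OC)ccc3O)C3(CO3)CC[C@]12C
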